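**Retrosynthetic overview**
- Cathayanon H ⇒ rings C and A opened together: the C2–O1 bond goes back to a 2′,4′,6′‑trihydroxychalcone (2R,3S)‑epoxide (inversion at C2), and the ring‑A bond C4a–C5 goes back to a linear epoxy 3,5,7‑triketo ester (Claisen).
- The triketo ester is carried as its lactone, a 6‑(glycidoylmethyl)‑4‑hydroxy‑2‑pyrone ⇒ triacetic acid lactone dianion + (2R,3S)‑epoxy morpholine amide (C4–C4a bond).
- Epoxy amide ⇒ (E)‑enamide by catalytic asymmetric nucleophilic epoxidation (sets both stereocentres, spares the prenyl alkenes) ⇒ aryl aldehyde by HWE.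
- Aldehyde ⇒ 4‑hydroxybenzaldehyde + two prenyl bromide, phenol masked as MOM ether.
- Ring order: B is bought; A (Claisen aromatisation) and then C (epoxide opening) are formed in the same final operation.

Assumption: in the Sm/(S)‑BINOL/Ph3As=O epoxidation the (S)‑ligand gives the (2R,3S)‑epoxy amide, as with the parent cinnamamides; the sense is confirmed on the first batch by chiral HPLC and rotation.

Abbreviation used in names: Ar = 4‑(methoxymethoxy)‑3,5‑bis(3‑methylbut‑2‑en‑1‑yl)phenyl.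

**Step 1**
Reactants: 1 4‑hydroxybenzaldehyde; 2 prenyl bromide (1‑bromo‑3‑methylbut‑2‑ene)
Product: 4 4‑hydroxy‑3,5‑bis(3‑methylbut‑2‑en‑1‑yl)benzaldehyde, via mono-prenyl aldehyde 3 (not isolated)
Conditions: 10% aq. KOH, 2 (2.5 equiv, in portions), 25 °C, 24 h; recovered 3 recycled
Reagents that add atoms: prenyl bromide (2), CC(C)=CCBr
Why: Ortho C‑alkylation of the phenoxide in water (phenoxide C‑prenylation) occurs twice via 3; the yield is modest because O‑prenylation competes, but it is one step from bulk chemicals.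

**Step 2**
Reactants: 4 4‑hydroxy‑3,5‑bis(3‑methylbut‑2‑en‑1‑yl)benzaldehyde; 5 chloromethyl methyl ether
Product: 6 4‑(methoxymethoxy)‑3,5‑bis(3‑methylbut‑2‑en‑1‑yl)benzaldehyde
Conditions: NaH, DMF, 0 °C; then 5, 0 → 25 °C
Reagents that add atoms: chloromethyl methyl ether (5), COCCl
Why: Williamson‑type O‑alkylation of the acidic para‑formyl phenoxide with the small, reactive MOMCl; the MOM ether blocks quinone‑methide opening of the later para epoxide and survives base, peroxide and organolithium conditions.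

**Step 3**
Reactants: 6 4‑(methoxymethoxy)‑3,5‑bis(3‑methylbut‑2‑en‑1‑yl)benzaldehyde; 7 diethyl (2‑morpholino‑2‑oxoethyl)phosphonate
Product: 8 (2E)‑3‑Ar‑1‑(morpholin‑4‑yl)prop‑2‑en‑1‑one
Conditions: NaH, THF, 0 → 25 °C
Reagents that add atoms: diethyl (2‑morpholino‑2‑oxoethyl)phosphonate (7), CCOP(=O)(OCC)CC(=O)N1CCOCC1
Why: Horner–Wadsworth–Emmons olefination with an amide‑stabilised phosphonate gives the (E)‑enamide selectively; the morpholine amide is the substrate class for step 4 and a Weinreb‑like acyl donor for step 5.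

**Step 4**
Reactants: 8 (2E)‑3‑Ar‑1‑(morpholin‑4‑yl)prop‑2‑en‑1‑one; 9 tert‑butyl hydroperoxide
Product: 10 [(2R,3S)‑3‑Ar‑oxiran‑2‑yl](morpholin‑4‑yl)methanone (trans epoxide)
Conditions: Sm(O‑i‑Pr)3/(S)‑BINOL/Ph3As=O (1:1:1, 10 mol %), 9 (1.5 equiv, decane), 4 Å MS, THF, 25 °C
Reagents that add atoms: tert‑butyl hydroperoxide (9), CC(C)(C)OO
Why: Catalytic asymmetric nucleophilic (Weitz–Scheffer‑type) epoxidation: the samarium‑bound peroxide adds 1,4 to the coordinated enamide on one face and the enolate closes on O–O, giving the trans (2R,3S) epoxide; this fixes C3 directly and C2 as its invertible precursor, and the electron‑rich prenyl alkenes do not react with a nucleophilic oxidant.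

**Step 5**
Reactants: 10 [(2R,3S)‑3‑Ar‑oxiran‑2‑yl](morpholin‑4‑yl)methanone; 11 4‑hydroxy‑6‑methyl‑2H‑pyran‑2‑one (triacetic acid lactone)
Product: 13 4‑hydroxy‑6‑{2‑[(2R,3S)‑3‑Ar‑oxiran‑2‑yl]‑2‑oxoethyl}‑2H‑pyran‑2‑one, via pyrone dianion 12 (not isolated)
Conditions: 11 (2.2 equiv), LDA (4.6 equiv, commercial solution), THF, −78 → −20 °C; then 10, −78 → −40 °C; AcOH quench at −78 °C, pH 5 work‑up
Reagents that add atoms: 4‑hydroxy‑6‑methyl‑2H‑pyran‑2‑one (11), CC1=CC(O)=CC(=O)O1
Why: Claisen‑type C‑acylation: the 6‑methyl carbanion of the dianion adds to the α‑oxygen‑activated morpholine amide at −78 °C faster than it attacks the epoxide, the hemiaminal alkoxide holds until the quench so there is no second addition, and neither stereocentre is touched.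

**Step 6**
Reactants: 13 4‑hydroxy‑6‑{2‑[(2R,3S)‑3‑Ar‑oxiran‑2‑yl]‑2‑oxoethyl}‑2H‑pyran‑2‑one
Product: 17 Cathayanon H, via epoxy triketo ester 14 (not isolated), via chalcone epoxide 15 (not isolated), via MOM dihydroflavonol 16 (not isolated)
Conditions: Mg(OMe)2 (6 equiv), degassed MeOH, 65 °C, Ar, until 13 is consumed; then 3 M HCl/MeOH, 0 → 45 °C (one pot)
Reagents that add atoms: none
Why: Proposed new method: methoxide opens the pyrone to the Mg‑chelated triketo ester 14, whose C6 carbon closes on the ester (Claisen mode, favoured when all ketones are enolised) and tautomerises to acylphloroglucinol 15 (ring A); on acidification the ortho phenol opens the protonated epoxide at the para‑alkoxybenzylic carbon (6‑endo) with inversion (S → R at C2) while C3 keeps the R configuration of the epoxide α‑carbon, giving 2,3‑trans ring C (16), and HCl/MeOH then removes the MOM group; the closest known chemistry is the biomimetic Mg(OMe)2‑mediated Claisen cyclisation of 6‑(2‑oxoalkyl)‑4‑hydroxy‑2‑pyrones and 3,5,7‑trioxo esters to acylphloroglucinols (which in the cinnamoyl series runs on to the flavanone), combined with the acid‑mediated cyclisation of 2′‑hydroxychalcone epoxides to trans‑dihydroflavonols.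

**Compound list**
1 | 4‑hydroxybenzaldehyde | O=Cc1ccc(O)cc1 | starting material
2 | prenyl bromide | CC(C)=CCBr | starting material
3 | 4‑hydroxy‑3‑(3‑methylbut‑2‑en‑1‑yl)benzaldehyde | O=Cc1ccc(O)c(CC=C(C)C)c1 | intermediate (not isolated)
4 | 4‑hydroxy‑3,5‑bis(3‑methylbut‑2‑en‑1‑yl)benzaldehyde | O=Cc1cc(CC=C(C)C)c(O)c(CC=C(C)C)c1 | intermediate
5 | chloromethyl methyl ether | COCCl | starting material
6 | 4‑(methoxymethoxy)‑3,5‑bis(3‑methylbut‑2‑en‑1‑yl)benzaldehyde | O=Cc1cc(CC=C(C)C)c(OCOC)c(CC=C(C)C)c1 | intermediate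
7 | diethyl (2‑morpholino‑2‑oxoethyl)phosphonate | CCOP(=O)(OCC)CC(=O)N1CCOCC1 | starting material
8 | (2E)‑3‑Ar‑1‑(morpholin‑4‑yl)prop‑2‑en‑1‑one | O=C(/C=C/c1cc(CC=C(C)C)c(OCOC)c(CC=C(C)C)c1)N1CCOCC1 | intermediate
9 | tert‑butyl hydroperoxide | CC(C)(C)OO | starting material
10 | [(2R,3S)‑3‑Ar‑oxiran‑2‑yl](morpholin‑4‑yl)methanone | O=C(N1CCOCC1)[C@@H]2O[C@H]2c3cc(CC=C(C)C)c(OCOC)c(CC=C(C)C)c3 | intermediate
11 | 4‑hydroxy‑6‑methyl‑2H‑pyran‑2‑one | CC1=CC(O)=CC(=O)O1 | starting material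
12 | dilithium dianion of 11 (4‑oxido, 6‑CH2 carbanion) | [Li+].[Li+].[CH2-]C1=CC([O-])=CC(=O)O1 | intermediate (not isolated)
13 | 4‑hydroxy‑6‑{2‑[(2R,3S)‑3‑Ar‑oxiran‑2‑yl]‑2‑oxoethyl}‑2H‑pyran‑2‑one | O=C(CC1=CC(O)=CC(=O)O1)[C@@H]2O[C@H]2c3cc(CC=C(C)C)c(OCOC)c(CC=C(C)C)c3 | intermediate
14 | methyl 7‑[(2R,3S)‑3‑Ar‑oxiran‑2‑yl]‑3,5,7‑trioxoheptanoate (as Mg enolate) | COC(=O)CC(=O)CC(=O)CC(=O)[C@@H]1O[C@H]1c2cc(CC=C(C)C)c(OCOC)c(CC=C(C)C)c2 | intermediate (not isolated)
15 | [(2R,3S)‑3‑Ar‑oxiran‑2‑yl](2,4,6‑trihydroxyphenyl)methanone | O=C(c1c(O)cc(O)cc1O)[C@@H]2O[C@H]2c3cc(CC=C(C)C)c(OCOC)c(CC=C(C)C)c3 | intermediate (not isolated)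
16 | (2R,3R)‑3,5,7‑trihydroxy‑2‑Ar‑2,3‑dihydro‑4H‑chromen‑4‑one (2,3‑trans) | COCOc1c(CC=C(C)C)cc([C@H]2Oc3cc(O)cc(O)c3C(=O)[C@@H]2O)cc1CC=C(C)C | intermediate (not isolated)
17 | Cathayanon H, (2R,3R)‑3,5,7‑trihydroxy‑2‑[4‑hydroxy‑3,5‑bis(3‑methylbut‑2‑en‑1‑yl)phenyl]‑2,3‑dihydro‑4H‑chromen‑4‑one | CC(C)=CCc1cc([C@H]2Oc3cc(O)cc(O)c3C(=O)[C@@H]2O)cc(CC=C(C)C)c1O | target

**Total step count:** 6. **Longest linear sequence:** 6 steps (1 → 4 → 6 → 8 → 10 → 13 → 17).

**Steps most likely to fail**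

The riskiest is step 6. The open triketo ester may cyclise in the aldol sense to a resorcylate. An enolate or phenoxide oxygen may attack the epoxide α‑carbon (furanone or aurone‑type products). Any 16 formed early may degrade in the hot basic stage. The fallback sets out from 10 and gives up building ring A. Phloroglucinol is protected (MOMCl, NaH, DMF) to 1,3,5‑tris(methoxymethoxy)benzene F1. n‑BuLi (THF, 0 °C) lithiates it between two OMOM groups to 2,4,6‑tris(methoxymethoxy)phenyllithium F2. Addition to 10 at −78 °C gives [(2R,3S)‑3‑Ar‑oxiran‑2‑yl][2,4,6‑tris(methoxymethoxy)phenyl]methanone F3. 3 M HCl/MeOH at 45 °C removes the four MOM groups and closes ring C by the same benzylic epoxide opening, coming back to the route at 17.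

Next is step 5. The pyrone dianion is poorly soluble and may open the epoxide or give a ketone that does not survive work‑up. The fallback sets out from 10, leaves out the pyrone and comes back at 14. Methyl 3,5‑dioxohexanoate (bought, or from dehydroacetic acid and Mg(OMe)2) is treated with LDA (3.1 equiv, THF, −78 → 0 °C) to give the trilithium trianion of methyl 3,5‑dioxohexanoate F4. Its terminal carbanion is acylated by 10 at −78 °C. A methanol quench leaves the polyenolate of 14 in the flask, and Mg(OMe)2/MeOH then HCl/MeOH are added as in step 6.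

Third is step 4. The peroxide addition may be slow on this electron‑rich, hindered enamide, or the ee may be too low. The fallback sets out from 6 and comes back at 13. Darzens condensation of 6 with methyl chloroacetate (NaOMe, MeOH, −10 → 20 °C) gives the racemic trans glycidate, methyl rac‑(2R,3S)‑3‑Ar‑oxirane‑2‑carboxylate F5. A lipase (Candida rugosa or Serratia marcescens, toluene/pH 8 buffer) hydrolyses the (2S,3R) ester, as in the resolution of the 4‑methoxyphenyl analogue, and leaves methyl (2R,3S)‑3‑Ar‑oxirane‑2‑carboxylate F6. F6 acylates the pyrone dianion 12 under the conditions of step 5 to give 13.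

**Further compounds**
F1 | step 6 | 1,3,5‑tris(methoxymethoxy)benzene | COCOc1cc(OCOC)cc(OCOC)c1
F2 | step 6 | 2,4,6‑tris(methoxymethoxy)phenyllithium | [Li]c1c(OCOC)cc(OCOC)cc1OCOC
F3 | step 6 | [(2R,3S)‑3‑Ar‑oxiran‑2‑yl][2,4,6‑tris(methoxymethoxy)phenyl]methanone | O=C(c1c(OCOC)cc(OCOC)cc1OCOC)[C@@H]2O[C@H]2c3cc(CC=C(C)C)c(OCOC)c(CC=C(C)C)c3
F4 | step 5 | trilithium trianion of methyl 3,5‑dioxohexanoate | [Li+].[Li+].[Li+].COC(=O)[CH-]C(=O)[CH-]C(=O)[CH2-]
F5 | step 4 | methyl rac‑(2R,3S)‑3‑Ar‑oxirane‑2‑carboxylate (racemic trans, both enantiomers written) | COC(=O)[C@@H]1O[C@H]1c2cc(CC=C(C)C)c(OCOC)c(CC=C(C)C)c2.COC(=O)[C@H]1O[C@@H]1c2cc(CC=C(C)C)c(OCOC)c(CC=C(C)C)c2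
F6 | step 4 | methyl (2R,3S)‑3‑Ar‑oxirane‑2‑carboxylate | COC(=O)[C@@H]1O[C@H]1c2cc(CC=C(C)C)c(OCOC)c(CC=C(C)C)c2
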